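**Retrosynthetic overview**

1. The target is a ring-A-opened abietane. On its tetralone (ring B: C-1 quaternary, C-2 CH, C-3 CH2, C-4 C=O) the isopropenyl group on C-2 and the 2-carboxyethyl chain on C-1 are cis, so they are the two ends of a six-membered ring A cut between the acid carbon and the sp2 carbon of the isopropenyl group.
2. Last disconnection: these two carbons are re-joined to a cis-fused hydrophenanthrene-2,9-dione carrying CH2OSO2Me on C-1; hydroxide-induced Grob fragmentation of this temporary ring A gives the acid and the isopropenyl group together.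
3. Key disconnection: in that tricycle the ring B ketone (C-9) and the ring A ketone (C-2) are 1,5-related through C-10 and C-10a. Ring B is therefore closed by the C-10–C-10a bond (C-3–C-2 of the tetralone) in an intramolecular Michael addition of an aryl methyl ketone enolate to a ring A enone, the new enolate being captured by formaldehyde; the aryl tether on the quaternary carbon allows only the cis fusion.
4. The Michael precursor comes from a 4-aryl-2,4-dimethylcyclohexenone (bromination, Br–Li exchange, acetaldehyde, oxidation), this from an asymmetric Robinson annulation of a 2-arylpropanal with ethyl vinyl ketone, and the aldehyde from 1,2,4-trimethoxybenzene by two directed lithiations.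
5. Order of ring formation: ring C (arene) is bought, ring A is built in step 5, ring B is closed in step 10, ring A is opened in step 13.

Key step: step 10

The proline-derived sulfonamide catalyst of step 5 is used as the enantiomer that delivers the (4R)-cyclohexenone.

**Route**

Step 1
Reactants: 1 1,2,4-trimethoxybenzene
Product: 3 2-(2,3,6-trimethoxyphenyl)propan-2-ol, via 2,3,6-trimethoxyphenyllithium 2 (not isolated)
Conditions: n-BuLi, THF, 0 °C to rt; acetone, −78 °C to rt; H2O
Reagents that add atoms: acetone CC(C)=O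
Why: Directed ortho-metalation takes place at C-3, the position flanked by two methoxy groups, and the aryllithium adds to acetone (1,2-addition).

Step 2
Reactants: 3 2-(2,3,6-trimethoxyphenyl)propan-2-ol
Product: 4 1,2,4-trimethoxy-3-(propan-2-yl)benzene
Conditions: Et3SiH, CF3CO2H, CH2Cl2, 0 °C to rt
Reagents that add atoms: none
Why: Ionic hydrogenation, in which the acid ionises the tertiary benzylic alcohol and Et3SiH delivers hydride to the cation.

Step 3
Reactants: 4 1,2,4-trimethoxy-3-(propan-2-yl)benzene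
Product: 6 1-[2,3,5-trimethoxy-4-(propan-2-yl)phenyl]ethan-1-one, via [2,3,5-trimethoxy-4-(propan-2-yl)phenyl]lithium 5 (not isolated)
Conditions: n-BuLi, TMEDA, Et2O, 0 °C; MeC(O)N(OMe)Me, −78 °C to 0 °C; H2O
Reagents that add atoms: N-methoxy-N-methylacetamide CC(=O)N(C)OC
Why: Directed ortho-metalation and Weinreb ketone synthesis; C-6–H is ortho to one and meta to two methoxy groups, whereas C-5–H is para to a methoxy group and its ortho methoxy group (on C-4) is held with its methyl toward C-5 by the isopropyl group, so deprotonation should occur at C-6.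

Step 4
Reactants: 6 1-[2,3,5-trimethoxy-4-(propan-2-yl)phenyl]ethan-1-one
Product: 8 2-[2,3,5-trimethoxy-4-(propan-2-yl)phenyl]propanal (racemic), via methyl enol ether 7 (not isolated)
Conditions: Ph3P(CH2OMe)Cl, KOtBu, THF, 0 °C to rt; then 2 M HCl, THF, rt
Reagents that add atoms: (methoxymethyl)triphenylphosphonium chloride COC[P+](c1ccccc1)(c1ccccc1)c1ccccc1.[Cl-]; water O
Why: Wittig methoxymethylenation and acid hydrolysis of the enol ether give the one-carbon homologated α-aryl aldehyde, whose stereocentre is re-formed in step 5.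

Step 5
Reactants: 8 2-[2,3,5-trimethoxy-4-(propan-2-yl)phenyl]propanal; 9 pent-1-en-3-one (ethyl vinyl ketone)
Product: 11 (4R)-2,4-dimethyl-4-[2,3,5-trimethoxy-4-(propan-2-yl)phenyl]cyclohex-2-en-1-one, via keto aldehyde 10 (not isolated)
Conditions: N-(4-dodecylbenzenesulfonyl)prolinamide (20 mol %, enantiomer giving the (4R) product), 4 Å MS, ClCH2CH2Cl, rt; then pyrrolidine (20 mol %), AcOH (20 mol %), 40 °C
Reagents that add atoms: none
Why: Organocatalytic asymmetric Robinson annulation (Yamada–Otani reaction), in which the chiral enamine of 8 adds to the vinyl ketone on one face and so sets the quaternary centre whatever the configuration of 8, and aldol condensation of the ethyl ketone onto the non-enolisable aldehyde closes ring A.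

Step 6
Reactants: 11 (4R)-2,4-dimethyl-4-[2,3,5-trimethoxy-4-(propan-2-yl)phenyl]cyclohex-2-en-1-one
Product: 12 (4R)-4-[2-bromo-3,5,6-trimethoxy-4-(propan-2-yl)phenyl]-2,4-dimethylcyclohex-2-en-1-one
Conditions: NBS, MeCN, 0 °C to rt
Reagents that add atoms: N-bromosuccinimide O=C1CCC(=O)N1Br
Why: Electrophilic aromatic bromination at the only free ring position, which is ortho and para to methoxy groups.

Step 7
Reactants: 12 (4R)-4-[2-bromo-3,5,6-trimethoxy-4-(propan-2-yl)phenyl]-2,4-dimethylcyclohex-2-en-1-one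
Product: 13 (4R)-4-[2-bromo-3,5,6-trimethoxy-4-(propan-2-yl)phenyl]-2,4-dimethylcyclohex-2-en-1-ol (both C-1 epimers)
Conditions: NaBH4, CeCl3·7H2O, MeOH, −20 °C
Reagents that add atoms: none
Why: Luche 1,2-reduction masks the ring A carbonyl group as an allylic alcohol for step 8; the epimer mixture is inconsequential because the carbinol is re-oxidised in step 9.

Step 8
Reactants: 13 (4R)-4-[2-bromo-3,5,6-trimethoxy-4-(propan-2-yl)phenyl]-2,4-dimethylcyclohex-2-en-1-ol
Product: 15 (4R)-4-[2-(1-hydroxyethyl)-3,5,6-trimethoxy-4-(propan-2-yl)phenyl]-2,4-dimethylcyclohex-2-en-1-ol (carbinol epimers), via aryllithium lithium alkoxide 14 (not isolated)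
Conditions: t-BuLi (3.2 equiv), THF, −78 °C; MeCHO, −78 °C to 0 °C; H2O
Reagents that add atoms: acetaldehyde CC=O
Why: Deprotonation of the alcohol and bromine–lithium exchange give a hindered aryllithium that should add to the small electrophile acetaldehyde.

Step 9
Reactants: 15 (4R)-4-[2-(1-hydroxyethyl)-3,5,6-trimethoxy-4-(propan-2-yl)phenyl]-2,4-dimethylcyclohex-2-en-1-ol
Product: 16 (4R)-4-[2-acetyl-3,5,6-trimethoxy-4-(propan-2-yl)phenyl]-2,4-dimethylcyclohex-2-en-1-one
Conditions: Dess–Martin periodinane, CH2Cl2, rt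
Reagents that add atoms: none
Why: Dess–Martin oxidation returns both secondary alcohols to the ketone level, giving the enone and the aryl methyl ketone.

Step 10
Reactants: 16 (4R)-4-[2-acetyl-3,5,6-trimethoxy-4-(propan-2-yl)phenyl]-2,4-dimethylcyclohex-2-en-1-one
Product: 19 (4aR,10aR)-1-(hydroxymethyl)-5,6,8-trimethoxy-1,4a-dimethyl-7-(propan-2-yl)-3,4,4a,10a-tetrahydrophenanthrene-2,9(1H,10H)-dione (C-1 epimers), via acetyl lithium enolate 17 (not isolated), via ring A lithium enolate 18 (not isolated)
Conditions: LiN(i-Pr)2 (1.1 equiv), THF, −78 °C then −40 °C; CH2O (gas, from cracked paraformaldehyde), −78 °C; AcOH, −78 °C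
Reagents that add atoms: formaldehyde C=O
Why: LiN(i-Pr)2 deprotonates the acetyl group to enolate 17, whose terminal carbon adds to the β-carbon of the ring A enone (intramolecular Michael addition) to give the tetrasubstituted ring A enolate 18, which is captured at carbon by monomeric formaldehyde (aldol), so that the quaternary C-1 with its CH2OH group is made in the same operation. The closest known reaction type is the intramolecular Michael addition of a ketone enolate to a cyclohexenone followed by trapping of the regiodefined product enolate (Michael–aldol tandem with formaldehyde). Ring B closes in the 6-(enolendo)-exo-trig mode. The new stereocentre C-10a is controlled by the quaternary centre C-4a: the nucleophile is tied through the aryl group to C-4a and must reach the neighbouring β-carbon axially from the face that carries the aryl group, so only the cis ring fusion can form, while the configuration at C-1 is not controlled and does not matter because C-1 becomes sp2 in step 13. The step needs site selectivity in the deprotonation and regiochemical fidelity of the second enolate: only the acetyl enolate can cyclise, the low temperature and the absence of free ketone should suppress proton transfer from C-10 before formaldehyde arrives, and once C-1 is quaternary a retro-Michael reaction is impossible.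

Step 11
Reactants: 19 (4aR,10aR)-1-(hydroxymethyl)-5,6,8-trimethoxy-1,4a-dimethyl-7-(propan-2-yl)-3,4,4a,10a-tetrahydrophenanthrene-2,9(1H,10H)-dione
Product: 20 [(4aR,10aR)-5,6,8-trimethoxy-1,4a-dimethyl-2,9-dioxo-7-(propan-2-yl)-1,2,3,4,4a,9,10,10a-octahydrophenanthren-1-yl]methyl methanesulfonate (C-1 epimers)
Conditions: MeSO2Cl, Et3N, CH2Cl2, 0 °C
Reagents that add atoms: methanesulfonyl chloride CS(=O)(=O)Cl
Why: Sulfonylation of the primary neopentyl alcohol, which cannot eliminate because C-1 is quaternary.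

Step 12
Reactants: 20 [(4aR,10aR)-5,6,8-trimethoxy-1,4a-dimethyl-2,9-dioxo-7-(propan-2-yl)-1,2,3,4,4a,9,10,10a-octahydrophenanthren-1-yl]methyl methanesulfonate
Product: 21 [(4aR,10aR)-5,6,8-trihydroxy-1,4a-dimethyl-2,9-dioxo-7-(propan-2-yl)-1,2,3,4,4a,9,10,10a-octahydrophenanthren-1-yl]methyl methanesulfonate (C-1 epimers)
Conditions: BBr3, CH2Cl2, −78 °C to 0 °C; H2O
Reagents that add atoms: none
Why: BBr3 cleavage of the three aryl methyl ethers (Lewis acid complexation, bromide attack on methyl), done before the alkene exists because the final phenol–isopropenyl array would cyclise to a chroman under acid.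

Step 13
Reactants: 21 [(4aR,10aR)-5,6,8-trihydroxy-1,4a-dimethyl-2,9-dioxo-7-(propan-2-yl)-1,2,3,4,4a,9,10,10a-octahydrophenanthren-1-yl]methyl methanesulfonate
Product: 22 3-[(1R,2S)-5,7,8-trihydroxy-1-methyl-4-oxo-6-(propan-2-yl)-2-(prop-1-en-2-yl)-1,2,3,4-tetrahydronaphthalen-1-yl]propanoic acid
Conditions: LiOH, THF/H2O (degassed, Ar), rt to 40 °C; then 1 M HCl to pH 3, 0 °C
Reagents that add atoms: lithium hydroxide [Li+].[OH-]
Why: Grob fragmentation, in which hydroxide adds to the ring A ketone and the alkoxide expels mesylate through the C-2–C-1 bond to give the carboxylic acid and the isopropenyl group at once, leaving both stereocentres untouched; degassed conditions protect the polyphenolate from air.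

**Compound list**

1 | 1,2,4-trimethoxybenzene | COc1ccc(OC)c(OC)c1 | starting material
2 | 2,3,6-trimethoxyphenyllithium | [Li]c1c(OC)ccc(OC)c1OC | intermediate
3 | 2-(2,3,6-trimethoxyphenyl)propan-2-ol | COc1ccc(OC)c(C(C)(C)O)c1OC | intermediate
4 | 1,2,4-trimethoxy-3-(propan-2-yl)benzene | COc1ccc(OC)c(C(C)C)c1OC | intermediate
5 | [2,3,5-trimethoxy-4-(propan-2-yl)phenyl]lithium | [Li]c1cc(OC)c(C(C)C)c(OC)c1OC | intermediate
6 | 1-[2,3,5-trimethoxy-4-(propan-2-yl)phenyl]ethan-1-one | CC(=O)c1cc(OC)c(C(C)C)c(OC)c1OC | intermediate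
7 | 1-(1-methoxyprop-1-en-2-yl)-2,3,5-trimethoxy-4-(propan-2-yl)benzene (E/Z mixture) | COC=C(C)c1cc(OC)c(C(C)C)c(OC)c1OC | intermediate
8 | 2-[2,3,5-trimethoxy-4-(propan-2-yl)phenyl]propanal (racemic) | CC(C=O)c1cc(OC)c(C(C)C)c(OC)c1OC | intermediate
9 | pent-1-en-3-one | CCC(=O)C=C | starting material
10 | (2S)-2-methyl-5-oxo-2-[2,3,5-trimethoxy-4-(propan-2-yl)phenyl]heptanal | CCC(=O)CC[C@](C)(C=O)c1cc(OC)c(C(C)C)c(OC)c1OC | intermediate
11 | (4R)-2,4-dimethyl-4-[2,3,5-trimethoxy-4-(propan-2-yl)phenyl]cyclohex-2-en-1-one | CC(C)c1c(OC)cc([C@]2(C)CCC(=O)C(C)=C2)c(OC)c1OC | intermediate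
12 | (4R)-4-[2-bromo-3,5,6-trimethoxy-4-(propan-2-yl)phenyl]-2,4-dimethylcyclohex-2-en-1-one | CC(C)c1c(OC)c(Br)c([C@]2(C)CCC(=O)C(C)=C2)c(OC)c1OC | intermediate
13 | (4R)-4-[2-bromo-3,5,6-trimethoxy-4-(propan-2-yl)phenyl]-2,4-dimethylcyclohex-2-en-1-ol (C-1 epimers) | CC(C)c1c(OC)c(Br)c([C@]2(C)CCC(O)C(C)=C2)c(OC)c1OC | intermediate
14 | lithium (4R)-4-[2-lithio-3,5,6-trimethoxy-4-(propan-2-yl)phenyl]-2,4-dimethylcyclohex-2-en-1-olate | CC(C)c1c(OC)c([Li])c([C@]2(C)CCC(O[Li])C(C)=C2)c(OC)c1OC | intermediate
15 | (4R)-4-[2-(1-hydroxyethyl)-3,5,6-trimethoxy-4-(propan-2-yl)phenyl]-2,4-dimethylcyclohex-2-en-1-ol (carbinol epimers) | CC(C)c1c(OC)c(C(C)O)c([C@]2(C)CCC(O)C(C)=C2)c(OC)c1OC | intermediate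
16 | (4R)-4-[2-acetyl-3,5,6-trimethoxy-4-(propan-2-yl)phenyl]-2,4-dimethylcyclohex-2-en-1-one | CC(C)c1c(OC)c(C(C)=O)c([C@]2(C)CCC(=O)C(C)=C2)c(OC)c1OC | intermediate
17 | lithium 1-{2-[(1R)-1,3-dimethyl-4-oxocyclohex-2-en-1-yl]-3,4,6-trimethoxy-5-(propan-2-yl)phenyl}ethen-1-olate | CC(C)c1c(OC)c(C(=C)O[Li])c([C@]2(C)CCC(=O)C(C)=C2)c(OC)c1OC | intermediate
18 | lithium (4aR,10aR)-5,6,8-trimethoxy-1,4a-dimethyl-9-oxo-7-(propan-2-yl)-3,4,4a,9,10,10a-hexahydrophenanthren-2-olate | COc1c(OC)c(C(C)C)c(OC)c2c1[C@]1(C)CCC(O[Li])=C(C)[C@@H]1CC2=O | intermediate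
19 | (4aR,10aR)-1-(hydroxymethyl)-5,6,8-trimethoxy-1,4a-dimethyl-7-(propan-2-yl)-3,4,4a,10a-tetrahydrophenanthrene-2,9(1H,10H)-dione (C-1 epimers) | COc1c(OC)c(C(C)C)c(OC)c2c1[C@]1(C)CCC(=O)C(C)(CO)[C@@H]1CC2=O | intermediate
20 | [(4aR,10aR)-5,6,8-trimethoxy-1,4a-dimethyl-2,9-dioxo-7-(propan-2-yl)-1,2,3,4,4a,9,10,10a-octahydrophenanthren-1-yl]methyl methanesulfonate (C-1 epimers) | COc1c(OC)c(C(C)C)c(OC)c2c1[C@]1(C)CCC(=O)C(C)(COS(C)(=O)=O)[C@@H]1CC2=O | intermediate
21 | [(4aR,10aR)-5,6,8-trihydroxy-1,4a-dimethyl-2,9-dioxo-7-(propan-2-yl)-1,2,3,4,4a,9,10,10a-octahydrophenanthren-1-yl]methyl methanesulfonate (C-1 epimers) | Oc1c(O)c(C(C)C)c(O)c2c1[C@]1(C)CCC(=O)C(C)(COS(C)(=O)=O)[C@@H]1CC2=O | intermediate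
22 | 3-[(1R,2S)-5,7,8-trihydroxy-1-methyl-4-oxo-6-(propan-2-yl)-2-(prop-1-en-2-yl)-1,2,3,4-tetrahydronaphthalen-1-yl]propanoic acid | C=C(C)[C@@H]1CC(=O)c2c(O)c(C(C)C)c(O)c(O)c2[C@]1(C)CCC(=O)O | target

**Step count and risks**

Total step count: 13. Longest linear sequence: 13 steps.

Steps most likely to fail:

1. Step 10. What may go wrong: deprotonation of the ring A methylene next to the enone carbonyl competes with deprotonation of the acetyl group, and proton transfer from C-10 to the ring A enolate before formaldehyde is captured would place the hydroxymethyl group on the wrong carbon or on uncyclised material. Fallback (sets out from 13, comes back at 19): bromine–lithium exchange on 13 as in step 8 (again through 14) and acylation with 2-chloro-N-methoxy-N-methylacetamide should give (4R)-4-[2-(chloroacetyl)-3,5,6-trimethoxy-4-(propan-2-yl)phenyl]-2,4-dimethylcyclohex-2-en-1-ol F1. MnO2 in CH2Cl2 should oxidise the allylic alcohol to the chloromethyl ketone enone F2. Zn and Me3SiCl in THF (reductive silylation of the α-chloro ketone) should give the silyl enol ether F3 regiospecifically and without base. Catalytic Me3SiOTf in CH2Cl2 at −78 °C should then bring about an intramolecular Mukaiyama–Michael addition with silyl transfer to the ring A trimethylsilyl enol ether F4, in which the position of the enol double bond is fixed. Yb(OTf)3 and aqueous CH2O in THF (hydroxymethylation of a silyl enol ether) should give 19.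

2. Step 5. What may go wrong: slow enamine formation from the α-branched, ortho-substituted aldehyde and insufficient facial discrimination in the Michael addition, which would lower conversion or enantiomeric purity. Fallback (sets out from 4, comes back at 11): lithiation of 4 as in step 3 (through 5) and transmetalation with MgBr2·OEt2 should give the arylmagnesium bromide F5. The coupling partner is made from 3-methylcyclohex-2-en-1-one: reduction with BH3·SMe2 and the catalyst (S)-1-methyl-3,3-diphenyltetrahydro-1H,3H-pyrrolo[1,2-c][1,3,2]oxazaborole should give (1R)-3-methylcyclohex-2-en-1-ol F6, and esterification with picolinic acid and N,N′-dicyclohexylcarbodiimide should give (1R)-3-methylcyclohex-2-en-1-yl pyridine-2-carboxylate F7. CuBr·SMe2-catalysed anti-SN2′ substitution should then give (3R)-3-methyl-3-[2,3,5-trimethoxy-4-(propan-2-yl)phenyl]cyclohex-1-ene F8; the aryl group enters on the face opposite to the leaving group, so the quaternary centre is set by 1,3-chirality transfer. Allylic oxidation with CrO3·3,5-dimethylpyrazole should give the enone F9, iodine and pyridine the α-iodo enone F10, and Stille methylation (Me4Sn, Pd(PPh3)4, CuI) 11.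

3. Step 3. What may go wrong: lithiation at the other free ring position (C-5), which would place the acetyl group on the wrong carbon. Fallback (sets out from 4, comes back at 6): electrophilic bromination of 4 with NBS, expected at C-5 (ortho and para to methoxy groups), should give 1-bromo-2,4,5-trimethoxy-3-(propan-2-yl)benzene F11. The single remaining ring C–H, now flanked by Br and OMe, should be removed by lithium 2,2,6,6-tetramethylpiperidide at −78 °C to give the aryllithium F12, which is acylated with N-methoxy-N-methylacetamide to the bromo ketone F13. Hydrogenolysis of the C–Br bond (H2, Pd/C, Et3N) should give 6.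

**Further compounds**

F1 | step 10 | (4R)-4-[2-(chloroacetyl)-3,5,6-trimethoxy-4-(propan-2-yl)phenyl]-2,4-dimethylcyclohex-2-en-1-ol (C-1 epimers) | CC(C)c1c(OC)c(C(=O)CCl)c([C@]2(C)CCC(O)C(C)=C2)c(OC)c1OC
F2 | step 10 | (4R)-4-[2-(chloroacetyl)-3,5,6-trimethoxy-4-(propan-2-yl)phenyl]-2,4-dimethylcyclohex-2-en-1-one | CC(C)c1c(OC)c(C(=O)CCl)c([C@]2(C)CCC(=O)C(C)=C2)c(OC)c1OC
F3 | step 10 | (4R)-2,4-dimethyl-4-{3,5,6-trimethoxy-4-(propan-2-yl)-2-[1-(trimethylsilyloxy)ethenyl]phenyl}cyclohex-2-en-1-one | CC(C)c1c(OC)c(C(=C)O[Si](C)(C)C)c([C@]2(C)CCC(=O)C(C)=C2)c(OC)c1OC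
F4 | step 10 | (4aR,10aR)-5,6,8-trimethoxy-1,4a-dimethyl-7-(propan-2-yl)-2-(trimethylsilyloxy)-4,4a,10,10a-tetrahydrophenanthren-9(3H)-one | COc1c(OC)c(C(C)C)c(OC)c2c1[C@]1(C)CCC(O[Si](C)(C)C)=C(C)[C@@H]1CC2=O
F5 | step 5 | bromo[2,3,5-trimethoxy-4-(propan-2-yl)phenyl]magnesium | Br[Mg]c1cc(OC)c(C(C)C)c(OC)c1OC
F6 | step 5 | (1R)-3-methylcyclohex-2-en-1-ol | O[C@H]1C=C(C)CCC1
F7 | step 5 | (1R)-3-methylcyclohex-2-en-1-yl pyridine-2-carboxylate | O=C(O[C@H]1C=C(C)CCC1)c1ccccn1
F8 | step 5 | (3R)-3-methyl-3-[2,3,5-trimethoxy-4-(propan-2-yl)phenyl]cyclohex-1-ene | CC(C)c1c(OC)cc([C@]2(C)CCCC=C2)c(OC)c1OC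
F9 | step 5 | (4R)-4-methyl-4-[2,3,5-trimethoxy-4-(propan-2-yl)phenyl]cyclohex-2-en-1-one | CC(C)c1c(OC)cc([C@]2(C)CCC(=O)C=C2)c(OC)c1OC
F10 | step 5 | (4R)-2-iodo-4-methyl-4-[2,3,5-trimethoxy-4-(propan-2-yl)phenyl]cyclohex-2-en-1-one | CC(C)c1c(OC)cc([C@]2(C)CCC(=O)C(I)=C2)c(OC)c1OC
F11 | step 3 | 1-bromo-2,4,5-trimethoxy-3-(propan-2-yl)benzene | Brc1cc(OC)c(OC)c(C(C)C)c1OC
F12 | step 3 | [2-bromo-3,5,6-trimethoxy-4-(propan-2-yl)phenyl]lithium | [Li]c1c(Br)c(OC)c(C(C)C)c(OC)c1OC
F13 | step 3 | 1-[2-bromo-3,5,6-trimethoxy-4-(propan-2-yl)phenyl]ethan-1-one | CC(=O)c1c(Br)c(OC)c(C(C)C)c(OC)c1OC
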